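## Retrosynthetic overview

1. Locants (3,7-dioxabicyclo[3.3.0]octane): C1 = bridgehead C–OH, C2 = ArCH on C1, O3, C4 = CH2 of ring A, C5 = bridgehead CH, C6 = second ArCH, O7, C8 = CH2 of ring B; Ar = 3,4-dimethoxyphenyl; the target is (1S,2R,5R,6R), with the C2 aryl exo (cis to the C1 hydroxyl) and the C6 aryl endo.
2. Last disconnection: C4 is carried as a lactone carbonyl and taken down to CH2 at the very end (lactol, then silane), so the O3–C4 bond of ring A is never broken once made.
3. Ring B (formed second): C5–C6 by intramolecular Claisen transfer of a veratroyl group from O7 to the C5 lactone enolate, giving the C6 hemiketal; exo hydride delivery to the C6 oxocarbenium ion then places the C6 aryl endo.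
4. Ring A (formed first, key step): aldol union of veratraldehyde with the dioxolanone enolate of (S)-malic acid at the fully substituted C1 (C1–C2 bond), and ring closure O3→C4 by γ-lactonisation in the same operation.
5. Enabling feature: the chain C8–C1(OH)–C5–C4 shared by rings A and B is (S)-malic acid in reduced form; C1 is α to the C8 carboxyl (enolisable, its configuration stored in a pivalaldehyde acetal) and the C4 carboxyl lies 1,4 to the benzylic oxygen O3, so the aldolate oxygen and C4 close ring A.

Key step: step 2

Remark: in the two silane reductions the acid (CF3CO2H, BF3·OEt2) only mediates ionisation and is not consumed by the equation R–OH + Et3SiH → R–H + Et3SiOH.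

## Route

Step 1
Reactants: 1 (S)-malic acid
Product: 2 2-[(2S,4S)-2-tert-butyl-5-oxo-1,3-dioxolan-4-yl]acetic acid (cis acetal)
Conditions: t-BuCHO, TsOH·H2O (cat.), H2SO4 (cat.), pentane, reflux (Dean–Stark); recrystallisation
Reagents that add atoms: pivalaldehyde, CC(C)(C)C=O
Why: Acid-catalysed acetalisation of the α-hydroxy acid unit (Seebach acetal for self-regeneration of stereocentres) should give the five-membered dioxolanone with the new acetal centre cis to the side chain under thermodynamic control, the cis isomer being enriched by crystallisation.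

Step 2
Reactants: 2 2-[(2S,4S)-2-tert-butyl-5-oxo-1,3-dioxolan-4-yl]acetic acid; 3 veratraldehyde
Product: 5 (2S,5R,6R)-2-tert-butyl-6-(3,4-dimethoxyphenyl)-1,3,7-trioxaspiro[4.4]nonane-4,8-dione, via aldol hydroxy acid 4 (not isolated)
Conditions: LiN(SiMe3)2 (2.2 equiv), THF, −78 °C; 3, −78 °C; 1 M HCl; then TsOH·H2O (cat.), CH2Cl2, rt
Reagents that add atoms: none
Why: Two equivalents of base give the carboxylate/dioxolanone-enolate dianion (the carboxylate shields the C5 methylene, and the ring acylal α-hydrogen at C1 is the most acidic C–H), whose lithium-chelated aldol addition to 3 makes the C1–C2 bond at the fully substituted carbon, and on acidification O3 of the resulting γ-hydroxy acid 4 attacks the C4 carboxyl to close ring A. The closest known reactions are the alkylations and aldol additions of Seebach dioxolanone enolates (self-regeneration of stereocentres) and the aldol–lactonisation route to paraconic acids. Ring A closes by 5-exo-trig acyl substitution (γ-lactonisation forming O3–C4); the only other acyl acceptor, the dioxolanone carbonyl C8, would require a β-lactone and should not compete. C1 is controlled by the tert-butyl group of the acetal, the aldehyde approaching the enolate face trans to it, so that C2 takes the place of the C1 hydrogen with retention and (S)-malic acid delivers (1S). C2 is controlled by a Zimmerman–Traxler chair with the aryl group equatorial: because the ring fixes C5 cis to the enolate oxygen, the C5/O3-syn adduct should form, which after lactonisation carries the aryl group cis to the C1 oxygen on ring A, i.e. (2R). The step therefore needs site-selective enolisation, face selectivity at both new centres and regioselective lactonisation, secured respectively by the carboxylate, by the acetal together with the closed transition state, and by ring size.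

Step 3
Reactants: 5 (2S,5R,6R)-2-tert-butyl-6-(3,4-dimethoxyphenyl)-1,3,7-trioxaspiro[4.4]nonane-4,8-dione
Product: 6 (2R,3R)-2-(3,4-dimethoxyphenyl)-3-hydroxy-5-oxooxolane-3-carboxylic acid
Conditions: 2 M HCl (aq), 1,4-dioxane, 60 °C
Reagents that add atoms: water, O
Why: Acid hydrolysis of the acylal (dioxolanone) unit should free the tertiary C1 hydroxyl and the C8 carboxylic acid with loss of pivalaldehyde, while the γ-lactone stays closed in aqueous acid and the benzylic C2–O3 bond is kept from ionising by its electron-poor neighbour C1, so no stereocentre is touched.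

Step 4
Reactants: 6 (2R,3R)-2-(3,4-dimethoxyphenyl)-3-hydroxy-5-oxooxolane-3-carboxylic acid
Product: 7 (4S,5R)-5-(3,4-dimethoxyphenyl)-4-hydroxy-4-(hydroxymethyl)oxolan-2-one
Conditions: BH3·THF (3 equiv), THF, 0 °C → rt; aqueous work-up
Reagents that add atoms: none
Why: Borane reduces a carboxylic acid (through its acyloxyborane) much faster than a lactone, so this chemoselective carboxylic acid reduction should take C8 to the primary alcohol and leave the ring A lactone intact.

Step 5
Reactants: 7 (4S,5R)-5-(3,4-dimethoxyphenyl)-4-hydroxy-4-(hydroxymethyl)oxolan-2-one; 8 3,4-dimethoxybenzoyl chloride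
Product: 9 [(2R,3S)-2-(3,4-dimethoxyphenyl)-3-hydroxy-5-oxooxolan-3-yl]methyl 3,4-dimethoxybenzoate
Conditions: Et3N (1.5 equiv), DMAP (cat.), CH2Cl2, 0 °C
Reagents that add atoms: none
Why: Selective esterification of the primary C8 hydroxyl over the hindered tertiary C1 hydroxyl should place the future C6 carbon and its aryl group on O7.

Step 6
Reactants: 9 [(2R,3S)-2-(3,4-dimethoxyphenyl)-3-hydroxy-5-oxooxolan-3-yl]methyl 3,4-dimethoxybenzoate
Product: 10 (1S,2R,5S)-2,6-bis(3,4-dimethoxyphenyl)-1,6-dihydroxy-3,7-dioxabicyclo[3.3.0]octan-4-one (cis-fused hemiketal; C6 anomers; same spatial arrangement at C5 as in 11)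
Conditions: LiN(i-Pr)2 (2.5 equiv), THF, −78 °C (inverse addition) → −40 °C; 1 M HCl, 0 °C
Reagents that add atoms: none
Why: The C1 alkoxide/C5 lactone enolate dianion (a Frater–Seebach-type β-oxido enolate that cannot eliminate) should attack the tethered benzoate carbonyl in a 5-exo-trig intramolecular Claisen condensation (O-to-C acyl transfer as in the Baker–Venkataraman reaction), and after acidification the C8 hydroxyl/C6 ketone pair should rest as the cis-fused hemiketal, the tether forcing the new C5–C6 bond cis to C8 so that H5 is cis to the C1 hydroxyl.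

Step 7
Reactants: 10 (1S,2R,5S)-2,6-bis(3,4-dimethoxyphenyl)-1,6-dihydroxy-3,7-dioxabicyclo[3.3.0]octan-4-one
Product: 11 (1S,2R,5R,6R)-2,6-bis(3,4-dimethoxyphenyl)-1-hydroxy-3,7-dioxabicyclo[3.3.0]octan-4-one
Conditions: Et3SiH (4 equiv), CF3CO2H, CH2Cl2, −20 → 0 °C
Reagents that add atoms: none
Why: In this ionic hydrogenation the acid ionises the hemiketal (or re-protonates its dehydration product, the C5=C6 enol ether) to the aryl-stabilised cyclic oxocarbenium ion, and silane hydride should enter from the convex face of the cis-fused bicycle (the face of H5), placing H6 exo and the C6 aryl endo as in the target.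

Step 8
Reactants: 11 (1S,2R,5R,6R)-2,6-bis(3,4-dimethoxyphenyl)-1-hydroxy-3,7-dioxabicyclo[3.3.0]octan-4-one
Product: 13 (+)-gmelinol, via lactol 12 (not isolated)
Conditions: i-Bu2AlH (2.3 equiv), CH2Cl2, −78 °C; potassium sodium tartrate (aq); then Et3SiH (3 equiv), BF3·OEt2 (1.5 equiv), CH2Cl2, −78 → −40 °C; NaHCO3 (aq)
Reagents that add atoms: none
Why: Half-reduction of the γ-lactone to the lactol and Lewis-acid-promoted silane reduction of the C4 oxocarbenium ion (reductive deoxygenation of a lactol) should turn C4=O into CH2 without cleaving the O3–C4 bond, and at low temperature the benzylic C2–O3 and C6–O7 bonds should not ionise, so no stereocentre is disturbed.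

## Compound list

1 | (S)-malic acid | OC(=O)C[C@H](O)C(=O)O | starting material
2 | 2-[(2S,4S)-2-tert-butyl-5-oxo-1,3-dioxolan-4-yl]acetic acid | OC(=O)C[C@@H]1O[C@H](C(C)(C)C)OC1=O | intermediate
3 | veratraldehyde (3,4-dimethoxybenzaldehyde) | COc1ccc(C=O)cc1OC | starting material
4 | 2-[(2S,4R)-2-tert-butyl-4-[(R)-(3,4-dimethoxyphenyl)(hydroxy)methyl]-5-oxo-1,3-dioxolan-4-yl]acetic acid (aldol hydroxy acid) | COc1ccc([C@@H](O)[C@@]2(CC(=O)O)O[C@H](C(C)(C)C)OC2=O)cc1OC | intermediate (not isolated)
5 | (2S,5R,6R)-2-tert-butyl-6-(3,4-dimethoxyphenyl)-1,3,7-trioxaspiro[4.4]nonane-4,8-dione | COc1ccc([C@H]2OC(=O)C[C@@]23O[C@H](C(C)(C)C)OC3=O)cc1OC | intermediate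
6 | (2R,3R)-2-(3,4-dimethoxyphenyl)-3-hydroxy-5-oxooxolane-3-carboxylic acid | COc1ccc([C@H]2OC(=O)C[C@]2(O)C(=O)O)cc1OC | intermediate
7 | (4S,5R)-5-(3,4-dimethoxyphenyl)-4-hydroxy-4-(hydroxymethyl)oxolan-2-one | COc1ccc([C@H]2OC(=O)C[C@]2(O)CO)cc1OC | intermediate
8 | 3,4-dimethoxybenzoyl chloride (veratroyl chloride) | COc1ccc(C(=O)Cl)cc1OC | starting material
9 | [(2R,3S)-2-(3,4-dimethoxyphenyl)-3-hydroxy-5-oxooxolan-3-yl]methyl 3,4-dimethoxybenzoate | COc1ccc([C@H]2OC(=O)C[C@]2(O)COC(=O)c3ccc(OC)c(OC)c3)cc1OC | intermediate
10 | (1S,2R,5S)-2,6-bis(3,4-dimethoxyphenyl)-1,6-dihydroxy-3,7-dioxabicyclo[3.3.0]octan-4-one (C6 anomers, in equilibrium with the open 3-aroyl lactone) | COc1ccc([C@H]2OC(=O)[C@@H]3C(O)(c4ccc(OC)c(OC)c4)OC[C@]23O)cc1OC | intermediate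
11 | (1S,2R,5R,6R)-2,6-bis(3,4-dimethoxyphenyl)-1-hydroxy-3,7-dioxabicyclo[3.3.0]octan-4-one | COc1ccc([C@H]2OC(=O)[C@@H]3[C@H](c4ccc(OC)c(OC)c4)OC[C@]23O)cc1OC | intermediate
12 | (1S,2R,5R,6R)-2,6-bis(3,4-dimethoxyphenyl)-3,7-dioxabicyclo[3.3.0]octane-1,4-diol (lactol, C4 anomers) | COc1ccc([C@H]2OC(O)[C@@H]3[C@H](c4ccc(OC)c(OC)c4)OC[C@]23O)cc1OC | intermediate (not isolated)
13 | (+)-gmelinol, (1S,2R,5R,6R)-2,6-bis(3,4-dimethoxyphenyl)-3,7-dioxabicyclo[3.3.0]octan-1-ol | COc1ccc([C@H]2OC[C@@H]3[C@H](c4ccc(OC)c(OC)c4)OC[C@]23O)cc1OC | target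

## Step count

Total steps: 8. Longest linear sequence: 8 steps, from (S)-malic acid 1.

## Steps most likely to fail

Step 2. The process at risk is weak face selectivity at the aldehyde carbon (C2) in the aldol addition, or collapse of the dioxolanone enolate before it is trapped. The fallback sets out from 2. The same dianion is C-acylated with 3,4-dimethoxybenzoyl chloride 8 (Claisen-type acylation, THF, −78 °C) to give the keto acid 2-[(2S,4R)-2-tert-butyl-4-(3,4-dimethoxybenzoyl)-5-oxo-1,3-dioxolan-4-yl]acetic acid F1, in which C1 is again set by the acetal. C2 is then set under reagent control by asymmetric transfer hydrogenation of the aryl ketone (RuCl[(S,S)-TsDPEN](p-cymene), HCO2H/Et3N), which by analogy with aryl alkyl ketones should give the (R)-carbinol. The hydroxy acid formed is 4, and acid lactonisation as in step 2 brings the route back at 5.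

Step 6. The process at risk is migration of the veratroyl group from the primary to the tertiary oxygen in the alkoxide, followed by β-elimination of veratrate from the lactone enolate, or incomplete C-acylation. The fallback sets out from 7 and leaves out ester 9. Diol 7 is treated with LiN(i-Pr)2 (3.3 equiv, THF, −78 °C) to give the bis-alkoxide lactone enolate, which undergoes an intermolecular crossed Claisen condensation with the non-enolisable methyl 3,4-dimethoxybenzoate. Both oxygens are then alkoxides and cannot leave, and the acyl group should enter C5 trans to the C1 oxide (Frater–Seebach sense), i.e. cis to C8. Acidification closes the hemiketal and the route comes back at 10; no new compound is made on the way (F0).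

Step 8. The process at risk is ionisation of the benzylic C–O bonds by the Lewis acid, leading to epimerisation at C6 or C2 or to reductive ring opening, together with over-reduction of the lactone in the hydride stage. The fallback sets out from 11. LiAlH4 (THF, 0 °C) reduces the lactone to the triol (3S,4R,5R)-5-(3,4-dimethoxyphenyl)-3-[(R)-(3,4-dimethoxyphenyl)(hydroxy)methyl]-4-(hydroxymethyl)oxolan-3-ol F2. A Mitsunobu cyclodehydration (PPh3, DIAD, THF, 0 °C → rt) then activates only the primary C4 hydroxyl, which the benzylic C2 hydroxyl displaces in a 5-exo-tet closure with retention at C2. This re-forms the O3–C4 bond under neutral conditions and comes back to the route at 13.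

## Further compounds

F1 | step 2 | 2-[(2S,4R)-2-tert-butyl-4-(3,4-dimethoxybenzoyl)-5-oxo-1,3-dioxolan-4-yl]acetic acid | COc1ccc(C(=O)[C@@]2(CC(=O)O)O[C@H](C(C)(C)C)OC2=O)cc1OC
F0 | step 6 | none | none
F2 | step 8 | (3S,4R,5R)-5-(3,4-dimethoxyphenyl)-3-[(R)-(3,4-dimethoxyphenyl)(hydroxy)methyl]-4-(hydroxymethyl)oxolan-3-ol | COc1ccc([C@@H](O)[C@@]2(O)CO[C@@H](c3ccc(OC)c(OC)c3)[C@H]2CO)cc1OC
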